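**Retrosynthetic overview**
- The target is read as four flavan-3-ol units with 4β→8 bonds: epigallocatechin (unit 1), epigallocatechin (unit 2), epigallocatechin 3-O-gallate (unit 3) and epicatechin (unit 4). Units 1, 2 and 4 come from natural (−)-epigallocatechin and (−)-epicatechin; only ring C of unit 3 is built.
- Late disconnections: benzyl ethers and a C8 bromine cap (hydrogenolysis), C4(unit 1)–C8(unit 2) (flavan-4-yl cation coupling), the gallate ester, and C4(unit 3)–C8(unit 4) (flavan-4-yl cation coupling).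
- Key disconnection: O1–C2 and C4–C4a of unit 3, giving a phenol that already carries unit 2 on the carbon that becomes C8, plus a cis-2,3-epoxy aldehyde that supplies C4, C3, C2 and the pyrogallol ring.
- Enabling feature: in ring A of unit 3 the phenolic oxygen on C8a and the nucleophilic carbon C4a are ortho neighbours on a phloroglucinol ring (a 1,3-O,C-dinucleophile), while C4–C3–C2 of ring C is a 1,3-dielectrophile at the oxidation level of an epoxy aldehyde, with C2 benzylic to the pyrogallol ring. Annulating onto the phenol fixes the 4→8 link by construction and leaves a C4 hydroxyl as leaving group for the next interflavan bond.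
- Ring order: the pyran rings of units 1, 2 and 4 pre-exist; ring C of unit 3 is the only ring formed (step 9).

Key step: step 9

Remark on the chemistry: all four units are 2R,3R (2,3-cis) and "4β" means trans to the 3-oxygen. The diol made in the key step is carried on as a mixture of C4 epimers and drawn without a descriptor there, because that carbon becomes a cation in the following coupling.

**Step 1**
Reactants: 1 (−)-epigallocatechin
Product: 2 5,7,3',4',5'-penta-O-benzyl-(−)-epigallocatechin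
Conditions: BnBr, K2CO3, DMF, −10 °C → rt, Ar
Reagents that add atoms: benzyl bromide, BrCc1ccccc1
Why: Williamson etherification with a weak base should alkylate the five phenols and leave the secondary 3-OH, while low temperature and exclusion of air limit C2 epimerisation and pyrogallol oxidation.

**Step 2**
Reactants: 2 5,7,3',4',5'-penta-O-benzyl-(−)-epigallocatechin
Product: 3 3,5,7,3',4',5'-hexa-O-benzyl-(−)-epigallocatechin
Conditions: NaH, BnBr, n-Bu4NI (cat.), DMF, 0 °C → rt
Reagents that add atoms: benzyl bromide, BrCc1ccccc1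
Why: Williamson etherification of the alkoxide should proceed without touching C2 or C3, since no free phenoxide remains that could open ring C.

**Step 3**
Reactants: 3 3,5,7,3',4',5'-hexa-O-benzyl-(−)-epigallocatechin
Product: 4 4β-(2-ethoxyethoxy)-3,5,7,3',4',5'-hexa-O-benzylepigallocatechin
Conditions: DDQ, HOCH2CH2OEt, CH2Cl2, rt
Reagents that add atoms: 2-ethoxyethanol, CCOCCO
Why: DDQ benzylic oxidation (hydride abstraction at C4, activated by the ring-A oxygens) gives the flavan-4-yl cation, which the alcohol should trap trans to the 3-benzyloxy group on the 2,3-cis ring (4β).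

**Step 4**
Reactants: 4 4β-(2-ethoxyethoxy)-3,5,7,3',4',5'-hexa-O-benzylepigallocatechin; 5 3,5-bis(benzyloxy)phenol
Product: 6 4β-[2-hydroxy-4,6-bis(benzyloxy)phenyl]-3,5,7,3',4',5'-hexa-O-benzylepigallocatechin
Conditions: 5 (4 equiv), BF3·OEt2 (0.5 equiv), CH2Cl2, −78 → −30 °C
Reagents that add atoms: none
Why: Friedel–Crafts capture of the flavan-4-yl cation (the reaction type of phloroglucinol adduct formation) should occur trans to the 3-substituent (4β) and mainly at one of the two equivalent carbons ortho to the free OH rather than at the single carbon between two benzyloxy groups; excess 5 suppresses self-condensation, and any para isomer is removed by chromatography.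

**Step 5**
Reactants: 7 3,4,5-tris(benzyloxy)benzaldehyde
Product: 8 methyl (Z)-3-[3,4,5-tris(benzyloxy)phenyl]prop-2-enoate
Conditions: (CF3CH2O)2P(O)CH2CO2Me, KN(SiMe3)2, 18-crown-6, THF, −78 °C
Reagents that add atoms: methyl bis(2,2,2-trifluoroethyl)phosphonoacetate, COC(=O)CP(=O)(OCC(F)(F)F)OCC(F)(F)F
Why: the Still–Gennari variant of the Horner–Wadsworth–Emmons olefination should give the Z-enoate by fast, kinetically controlled elimination from the electron-poor phosphonate adduct.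

**Step 6**
Reactants: 8 methyl (Z)-3-[3,4,5-tris(benzyloxy)phenyl]prop-2-enoate
Product: 9 (Z)-3-[3,4,5-tris(benzyloxy)phenyl]prop-2-en-1-ol
Conditions: i-Bu2AlH, CH2Cl2, −78 °C; aq. KNaC4H4O6
Reagents that add atoms: none
Why: 1,2-reduction of the conjugated ester by the aluminium hydride should give the allylic alcohol with the Z geometry intact.

**Step 7**
Reactants: 9 (Z)-3-[3,4,5-tris(benzyloxy)phenyl]prop-2-en-1-ol
Product: 10 [(2R,3S)-3-[3,4,5-tris(benzyloxy)phenyl]oxiran-2-yl]methanol (cis-epoxide)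
Conditions: Ti(OiPr)4 (cat.), D-(−)-diisopropyl tartrate (cat.), t-BuOOH, 4 Å MS, CH2Cl2, −20 °C
Reagents that add atoms: tert-butyl hydroperoxide, CC(C)(C)OO
Why: Sharpless asymmetric epoxidation with the D-(−)-tartrate should deliver oxygen to the alkene face that gives the 2R carbinol-side carbon, and syn addition to the Z-alkene fixes the cis (2R,3S) epoxide whose two carbons become C3 and C2 of unit 3.

**Step 8**
Reactants: 10 [(2R,3S)-3-[3,4,5-tris(benzyloxy)phenyl]oxiran-2-yl]methanol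
Product: 11 (2S,3S)-3-[3,4,5-tris(benzyloxy)phenyl]oxirane-2-carbaldehyde (cis-epoxide)
Conditions: Dess–Martin periodinane, NaHCO3, CH2Cl2, 0 °C
Reagents that add atoms: none
Why: buffered Dess–Martin oxidation should convert the primary alcohol into the aldehyde without opening the aryl epoxide or epimerising the oxirane carbon, which enolises reluctantly.

**Step 9**
Reactants: 6 4β-[2-hydroxy-4,6-bis(benzyloxy)phenyl]-3,5,7,3',4',5'-hexa-O-benzylepigallocatechin; 11 (2S,3S)-3-[3,4,5-tris(benzyloxy)phenyl]oxirane-2-carbaldehyde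
Product: 13 hexa-O-benzylepigallocatechin-(4β→8)-[5,7,3',4',5'-penta-O-benzylepigallocatechin-4-ol] (unit 3: 2R and 2,3-cis; both C4 epimers), via titanium-bound ortho-(2,3-epoxy-1-hydroxypropyl)phenol 12 (not isolated)
Conditions: Ti(OiPr)4 (1.1 equiv), toluene, rt, then evaporation of i-PrOH; 11 (1.2 equiv), toluene, 0 → 40 °C; aq. KNaC4H4O6
Reagents that add atoms: none
Why: Proposed new method: ligand exchange gives the aryloxytitanium triisopropoxide of 6, whose titanium binds the aldehyde of 11 and delivers it to the only free ortho carbon through a six-membered transition state (C4–C4a bond), and in the resulting titanium epoxy alkoxide 12 the titanium-bound phenoxide oxygen then opens the epoxide at its distal, benzylic carbon (O1–C2 bond). The closest known reactions are the ortho-specific hydroxyalkylation of titanium and magnesium phenoxides with α-oxygenated aldehydes and the Ti(OiPr)4-mediated C-3-selective opening of 2,3-epoxy alcohols, in which 3-aryl glycidols open at the benzylic carbon with inversion; their merger into one phenol annulation has not been shown. Ring C closes by a 6-endo-tet epoxide opening, preferred over the 5-exo mode because C2 is benzylic to the tris(benzyloxy)phenyl ring and is the epoxide carbon remote from the titanium alkoxide. C2 is set by inversion of the (3S) oxirane carbon to 2R, C3 keeps its C–O bond and hence its configuration so the cis-epoxide becomes the 2,3-cis ring, and C4 forms as an epimer mixture that is erased in step 12. The step needs ortho rather than para C-alkylation (secured by the phenoxide–titanium template, since the para carbon cannot reach the bound aldehyde), SN2 rather than SN1 opening at C2 (the aryl ring has one para and two meta oxygens and the medium is only weakly Lewis acidic), and no ionisation of the electron-rich benzylic alkoxide to an ortho-quinone methide (it is held as a titanium chelate at or below 40 °C with near-equimolar partners).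

**Step 10**
Reactants: 14 (−)-epicatechin
Product: 15 5,7,3',4'-tetra-O-benzyl-(−)-epicatechin
Conditions: BnBr, K2CO3, DMF, 0 °C → rt, Ar
Reagents that add atoms: benzyl bromide, BrCc1ccccc1
Why: Williamson etherification with a weak base should alkylate the four phenols selectively over the secondary 3-OH.

**Step 11**
Reactants: 15 5,7,3',4'-tetra-O-benzyl-(−)-epicatechin
Product: 16 3,5,7,3',4'-penta-O-benzyl-(−)-epicatechin
Conditions: NaH, BnBr, DMF, 0 °C → rt
Reagents that add atoms: benzyl bromide, BrCc1ccccc1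
Why: Williamson etherification of the 3-alkoxide masks the only hydroxyl of unit 4, so that later only the 3-OH of unit 3 is free for esterification.

**Step 12**
Reactants: 13 hexa-O-benzylepigallocatechin-(4β→8)-[5,7,3',4',5'-penta-O-benzylepigallocatechin-4-ol]; 16 3,5,7,3',4'-penta-O-benzyl-(−)-epicatechin
Product: 17 hexa-O-benzylepigallocatechin-(4β→8)-[5,7,3',4',5'-penta-O-benzylepigallocatechin]-(4β→8)-[3,5,7,3',4'-penta-O-benzylepicatechin] (free 3-OH on unit 3)
Conditions: 16 (4 equiv), BF3·OEt2 (0.5 equiv), 4 Å MS, CH2Cl2, −78 → −20 °C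
Reagents that add atoms: none
Why: in this leucoanthocyanidin-type Friedel–Crafts condensation both C4 epimers of 13 should ionise to the same flavan-4-yl cation, which C8 of 16 attacks trans to the 3-oxygen of the 2,3-cis ring (4β, 3,4-trans) and in preference to C6, while the excess of 16 outcompetes the free C8 of unit 2.

**Step 13**
Reactants: 17 the trimer with free 3-OH on unit 3; 18 3,4,5-tris(benzyloxy)benzoic acid
Product: 19 hexa-O-benzylepigallocatechin-(4β→8)-[5,7,3',4',5'-penta-O-benzylepigallocatechin 3-O-(3,4,5-tris(benzyloxy)benzoate)]-(4β→8)-[3,5,7,3',4'-penta-O-benzylepicatechin]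
Conditions: 18 (3 equiv), DCC, DMAP (cat.), CH2Cl2, rt
Reagents that add atoms: none
Why: Steglich esterification should acylate the only free hydroxyl of 17 without touching any stereocentre.

**Step 14**
Reactants: 4 4β-(2-ethoxyethoxy)-3,5,7,3',4',5'-hexa-O-benzylepigallocatechin
Product: 20 8-bromo-4β-(2-ethoxyethoxy)-3,5,7,3',4',5'-hexa-O-benzylepigallocatechin
Conditions: NBS, CH2Cl2, −78 → 0 °C
Reagents that add atoms: N-bromosuccinimide, O=C1CCC(=O)N1Br
Why: electrophilic aromatic bromination should go to C8, the most nucleophilic free position of benzylated flavan-3-ols, and the bromine caps that carbon so the electrophile cannot add to itself and the product cannot grow further.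

**Step 15**
Reactants: 19 the galloylated trimer; 20 8-bromo-4β-(2-ethoxyethoxy)-3,5,7,3',4',5'-hexa-O-benzylepigallocatechin
Product: 21 bromine-capped, perbenzylated tetramer
Conditions: 20 (1.5 equiv), TMSOTf (cat.), CH2Cl2, −78 °C; Et3N quench
Reagents that add atoms: none
Why: Lewis-acid interflavan Friedel–Crafts coupling should join the flavan-4-yl cation from 20 to C8 of unit 2, the only free C8 in 19 (the C6 carbons lie between two benzyloxy groups), trans to the 3-benzyloxy group of the cation (4β).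

**Step 16**
Reactants: 21 the bromine-capped, perbenzylated tetramer
Product: 22 target
Conditions: H2 (1 atm), Pd(OH)2/C, Et3N (1.2 equiv), THF/MeOH/H2O, rt
Reagents that add atoms: none
Why: catalytic hydrogenolysis should cleave all 25 benzyl ethers and the aryl C–Br bond while leaving the gallate ester, the interflavan bonds and every stereocentre intact, with the amine taking up the HBr that could otherwise cleave interflavan bonds.

**Compound list**
1 | (−)-epigallocatechin | O[C@@H]1Cc2c(O)cc(O)cc2O[C@@H]1c1cc(O)c(O)c(O)c1 | starting material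
2 | 5,7,3',4',5'-penta-O-benzyl-(−)-epigallocatechin | O[C@@H]1Cc2c(OCc3ccccc3)cc(OCc3ccccc3)cc2O[C@@H]1c1cc(OCc2ccccc2)c(OCc2ccccc2)c(OCc2ccccc2)c1 | intermediate
3 | 3,5,7,3',4',5'-hexa-O-benzyl-(−)-epigallocatechin | c1ccccc1CO[C@@H]1Cc2c(OCc3ccccc3)cc(OCc3ccccc3)cc2O[C@@H]1c1cc(OCc2ccccc2)c(OCc2ccccc2)c(OCc2ccccc2)c1 | intermediate
4 | 4β-(2-ethoxyethoxy)-hexa-O-benzylepigallocatechin | CCOCCO[C@H]1c2c(OCc3ccccc3)cc(OCc3ccccc3)cc2O[C@H](c2cc(OCc3ccccc3)c(OCc3ccccc3)c(OCc3ccccc3)c2)[C@@H]1OCc1ccccc1 | intermediate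
5 | 3,5-bis(benzyloxy)phenol | Oc1cc(OCc2ccccc2)cc(OCc2ccccc2)c1 | starting material
6 | 4β-[2-hydroxy-4,6-bis(benzyloxy)phenyl]-hexa-O-benzylepigallocatechin | Oc1cc(OCc2ccccc2)cc(OCc2ccccc2)c1[C@H]1c2c(OCc3ccccc3)cc(OCc3ccccc3)cc2O[C@H](c2cc(OCc3ccccc3)c(OCc3ccccc3)c(OCc3ccccc3)c2)[C@@H]1OCc1ccccc1 | intermediate
7 | 3,4,5-tris(benzyloxy)benzaldehyde | O=Cc1cc(OCc2ccccc2)c(OCc2ccccc2)c(OCc2ccccc2)c1 | starting material
8 | methyl (Z)-3-[3,4,5-tris(benzyloxy)phenyl]prop-2-enoate | COC(=O)/C=C\c1cc(OCc2ccccc2)c(OCc2ccccc2)c(OCc2ccccc2)c1 | intermediate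
9 | (Z)-3-[3,4,5-tris(benzyloxy)phenyl]prop-2-en-1-ol | OC/C=C\c1cc(OCc2ccccc2)c(OCc2ccccc2)c(OCc2ccccc2)c1 | intermediate
10 | [(2R,3S)-3-[3,4,5-tris(benzyloxy)phenyl]oxiran-2-yl]methanol | OC[C@H]1O[C@H]1c1cc(OCc2ccccc2)c(OCc2ccccc2)c(OCc2ccccc2)c1 | intermediate
11 | (2S,3S)-3-[3,4,5-tris(benzyloxy)phenyl]oxirane-2-carbaldehyde | O=C[C@H]1O[C@H]1c1cc(OCc2ccccc2)c(OCc2ccccc2)c(OCc2ccccc2)c1 | intermediate
12 | ortho-hydroxyalkylation adduct of 6 and 11 (titanium chelate, drawn as the free epoxy diol; carbinol carbon as both epimers) | OC([C@H]1O[C@H]1c1cc(OCc2ccccc2)c(OCc2ccccc2)c(OCc2ccccc2)c1)c1c(O)c([C@H]2c3c(OCc4ccccc4)cc(OCc4ccccc4)cc3O[C@H](c3cc(OCc4ccccc4)c(OCc4ccccc4)c(OCc4ccccc4)c3)[C@@H]2OCc2ccccc2)c(OCc2ccccc2)cc1OCc1ccccc1 | intermediate (not isolated)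
13 | hexa-O-benzylepigallocatechin-(4β→8)-[penta-O-benzylepigallocatechin-4-ol] (both C4 epimers) | O[C@@H]1C(O)c2c(OCc3ccccc3)cc(OCc3ccccc3)c([C@H]3c4c(OCc5ccccc5)cc(OCc5ccccc5)cc4O[C@H](c4cc(OCc5ccccc5)c(OCc5ccccc5)c(OCc5ccccc5)c4)[C@@H]3OCc3ccccc3)c2O[C@@H]1c1cc(OCc2ccccc2)c(OCc2ccccc2)c(OCc2ccccc2)c1 | intermediate
14 | (−)-epicatechin | O[C@@H]1Cc2c(O)cc(O)cc2O[C@@H]1c1ccc(O)c(O)c1 | starting material
15 | 5,7,3',4'-tetra-O-benzyl-(−)-epicatechin | O[C@@H]1Cc2c(OCc3ccccc3)cc(OCc3ccccc3)cc2O[C@@H]1c1ccc(OCc2ccccc2)c(OCc2ccccc2)c1 | intermediate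
16 | 3,5,7,3',4'-penta-O-benzyl-(−)-epicatechin | c1ccccc1CO[C@@H]1Cc2c(OCc3ccccc3)cc(OCc3ccccc3)cc2O[C@@H]1c1ccc(OCc2ccccc2)c(OCc2ccccc2)c1 | intermediate
17 | benzylated trimer with free 3-OH on unit 3 | O[C@@H]1[C@@H](c2c(OCc4ccccc4)cc(OCc4ccccc4)c3c2O[C@H](c2ccc(OCc4ccccc4)c(OCc4ccccc4)c2)[C@H](OCc4ccccc4)C3)c2c(OCc3ccccc3)cc(OCc3ccccc3)c([C@H]3c4c(OCc5ccccc5)cc(OCc5ccccc5)cc4O[C@H](c4cc(OCc5ccccc5)c(OCc5ccccc5)c(OCc5ccccc5)c4)[C@@H]3OCc3ccccc3)c2O[C@@H]1c1cc(OCc2ccccc2)c(OCc2ccccc2)c(OCc2ccccc2)c1 | intermediate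
18 | 3,4,5-tris(benzyloxy)benzoic acid | OC(=O)c1cc(OCc2ccccc2)c(OCc2ccccc2)c(OCc2ccccc2)c1 | starting material
19 | benzylated trimer, unit 3 as 3-O-[3,4,5-tris(benzyloxy)benzoate] | O=C(O[C@@H]1[C@@H](c2c(OCc4ccccc4)cc(OCc4ccccc4)c3c2O[C@H](c2ccc(OCc4ccccc4)c(OCc4ccccc4)c2)[C@H](OCc4ccccc4)C3)c2c(OCc3ccccc3)cc(OCc3ccccc3)c([C@H]3c4c(OCc5ccccc5)cc(OCc5ccccc5)cc4O[C@H](c4cc(OCc5ccccc5)c(OCc5ccccc5)c(OCc5ccccc5)c4)[C@@H]3OCc3ccccc3)c2O[C@@H]1c1cc(OCc2ccccc2)c(OCc2ccccc2)c(OCc2ccccc2)c1)c1cc(OCc2ccccc2)c(OCc2ccccc2)c(OCc2ccccc2)c1 | intermediate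
20 | 8-bromo-4β-(2-ethoxyethoxy)-hexa-O-benzylepigallocatechin | CCOCCO[C@H]1c2c(OCc3ccccc3)cc(OCc3ccccc3)c(Br)c2O[C@H](c2cc(OCc3ccccc3)c(OCc3ccccc3)c(OCc3ccccc3)c2)[C@@H]1OCc1ccccc1 | intermediate
21 | bromine-capped, perbenzylated tetramer | O=C(O[C@@H]1[C@@H](c2c(OCc4ccccc4)cc(OCc4ccccc4)c3c2O[C@H](c2ccc(OCc4ccccc4)c(OCc4ccccc4)c2)[C@H](OCc4ccccc4)C3)c2c(OCc3ccccc3)cc(OCc3ccccc3)c([C@H]3c4c(OCc5ccccc5)cc(OCc5ccccc5)c([C@H]5c6c(OCc7ccccc7)cc(OCc7ccccc7)c(Br)c6O[C@H](c6cc(OCc7ccccc7)c(OCc7ccccc7)c(OCc7ccccc7)c6)[C@@H]5OCc5ccccc5)c4O[C@H](c4cc(OCc5ccccc5)c(OCc5ccccc5)c(OCc5ccccc5)c4)[C@@H]3OCc3ccccc3)c2O[C@@H]1c1cc(OCc2ccccc2)c(OCc2ccccc2)c(OCc2ccccc2)c1)c1cc(OCc2ccccc2)c(OCc2ccccc2)c(OCc2ccccc2)c1 | intermediate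
22 | target | O=C(O[C@@H]1[C@@H](c2c(O)cc(O)c3c2O[C@H](c2ccc(O)c(O)c2)[C@H](O)C3)c2c(O)cc(O)c([C@H]3c4c(O)cc(O)c([C@H]5c6c(O)cc(O)cc6O[C@H](c6cc(O)c(O)c(O)c6)[C@@H]5O)c4O[C@H](c4cc(O)c(O)c(O)c4)[C@@H]3O)c2O[C@@H]1c1cc(O)c(O)c(O)c1)c1cc(O)c(O)c(O)c1 | target

**Totals**
Total step count: 16.
Longest linear sequence: 9 steps (steps 1, 2, 3, 4, 9, 12, 13, 15, 16; the epoxy aldehyde branch through steps 5–8 is equally long).

**Steps most likely to fail**

Step 9. The annulation may stall after the C–C bond is formed, close in the 5-exo sense, open the epoxide through an open benzylic cation with loss of the 2,3-cis relationship, or lose material by ionisation of the benzylic titanium alkoxide and addition of a second phenol. The fallback uses only known chemistry and takes unit 3 from the natural series instead of building its ring. It sets out from 2: DDQ and 2-ethoxyethanol in CH2Cl2 should give 4β-(2-ethoxyethoxy)-5,7,3',4',5'-penta-O-benzylepigallocatechin F1. TMSOTf-catalysed coupling of F1 with excess 16 at −78 °C should give the dimer penta-O-benzylepigallocatechin-(4β→8)-penta-O-benzylepicatechin F2, with a free 3-OH on the upper unit. Coupling of F2 (in excess, recovered) with 4 under TMSOTf at −78 °C should attach unit 2 at the free C8 of the upper unit and return to the route at 17. The price is that the 4→8 link between units 2 and 3 then rests on C8 over C6 selectivity and on stoichiometry instead of being fixed by construction.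

Step 15. A hindered cation must find one carbon on a very large nucleophile; slow conversion, competing attack at the C6 positions and acid-induced scrambling of the interflavan bonds already present are the likely failure processes. The fallback attaches unit 1 before ring C of unit 3 is built and sets out from 20 and 3. TMSOTf-catalysed coupling with 3 in excess should give the capped dimer 8-bromo-hexa-O-benzylepigallocatechin-(4β→8)-hexa-O-benzylepigallocatechin F3. DDQ and 2-ethoxyethanol should oxidise the only remaining C4 methylene to give its 4β-(2-ethoxyethoxy) derivative F4. BF3·OEt2 with excess 5, as in step 4, should give the capped dimer 4β-[2-hydroxy-4,6-bis(benzyloxy)phenyl] adduct F5. The conditions of step 9 with 11 should give the capped trimeric flavan-3,4-diol F6, and the conditions of step 12 with 16 the capped tetramer with free 3-OH on unit 3 F7. Esterification with 18 as in step 13 returns to the route at 21. This fallback relies on step 9 working on a larger phenol, but every interflavan coupling then uses a cheap partner in excess.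

Step 7. Z-allylic alcohols are slow and less selective substrates for the titanium–tartrate system, and the electron-rich aryl epoxide may be opened by the alkoxide medium, so low enantiomeric purity and ring-opened by-products are the risks. The fallback replaces hydroxyl-directed epoxidation by catalyst-controlled epoxidation of the conjugated cis-ester and sets out from 8. Epoxidation with NaOCl, 4-phenylpyridine N-oxide and the (S,S) enantiomer of [N,N'-bis(3,5-di-tert-butylsalicylidene)cyclohexane-1,2-diaminato]MnCl (a trivalent manganese complex; the enantiomer that turns cis-cinnamates into (2S,3S)-glycidates) in CH2Cl2 at 0 °C should give methyl (2S,3S)-3-[3,4,5-tris(benzyloxy)phenyl]oxirane-2-carboxylate F8. Reduction of the ester with NaBH4 in MeOH/THF at 0 °C returns to the route at 10.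

**Further compounds**
F1 | step 9 | 4β-(2-ethoxyethoxy)-5,7,3',4',5'-penta-O-benzylepigallocatechin | CCOCCO[C@H]1c2c(OCc3ccccc3)cc(OCc3ccccc3)cc2O[C@H](c2cc(OCc3ccccc3)c(OCc3ccccc3)c(OCc3ccccc3)c2)[C@@H]1O
F2 | step 9 | penta-O-benzylepigallocatechin-(4β→8)-penta-O-benzylepicatechin | O[C@@H]1[C@@H](c2c(OCc4ccccc4)cc(OCc4ccccc4)c3c2O[C@H](c2ccc(OCc4ccccc4)c(OCc4ccccc4)c2)[C@H](OCc4ccccc4)C3)c2c(OCc3ccccc3)cc(OCc3ccccc3)cc2O[C@@H]1c1cc(OCc2ccccc2)c(OCc2ccccc2)c(OCc2ccccc2)c1
F3 | step 15 | 8-bromo-hexa-O-benzylepigallocatechin-(4β→8)-hexa-O-benzylepigallocatechin | c1ccccc1CO[C@@H]1Cc2c(OCc3ccccc3)cc(OCc3ccccc3)c([C@H]3c4c(OCc5ccccc5)cc(OCc5ccccc5)c(Br)c4O[C@H](c4cc(OCc5ccccc5)c(OCc5ccccc5)c(OCc5ccccc5)c4)[C@@H]3OCc3ccccc3)c2O[C@@H]1c1cc(OCc2ccccc2)c(OCc2ccccc2)c(OCc2ccccc2)c1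
F4 | step 15 | 4β-(2-ethoxyethoxy) derivative of F3 at the lower unit | CCOCCO[C@H]1c2c(OCc3ccccc3)cc(OCc3ccccc3)c([C@H]3c4c(OCc5ccccc5)cc(OCc5ccccc5)c(Br)c4O[C@H](c4cc(OCc5ccccc5)c(OCc5ccccc5)c(OCc5ccccc5)c4)[C@@H]3OCc3ccccc3)c2O[C@H](c2cc(OCc3ccccc3)c(OCc3ccccc3)c(OCc3ccccc3)c2)[C@@H]1OCc1ccccc1
F5 | step 15 | capped dimer 4β-[2-hydroxy-4,6-bis(benzyloxy)phenyl] adduct | Oc1cc(OCc2ccccc2)cc(OCc2ccccc2)c1[C@H]1c2c(OCc3ccccc3)cc(OCc3ccccc3)c([C@H]3c4c(OCc5ccccc5)cc(OCc5ccccc5)c(Br)c4O[C@H](c4cc(OCc5ccccc5)c(OCc5ccccc5)c(OCc5ccccc5)c4)[C@@H]3OCc3ccccc3)c2O[C@H](c2cc(OCc3ccccc3)c(OCc3ccccc3)c(OCc3ccccc3)c2)[C@@H]1OCc1ccccc1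
F6 | step 15 | capped trimeric flavan-3,4-diol (both C4 epimers) | O[C@@H]1C(O)c2c(OCc3ccccc3)cc(OCc3ccccc3)c([C@H]3c4c(OCc5ccccc5)cc(OCc5ccccc5)c([C@H]5c6c(OCc7ccccc7)cc(OCc7ccccc7)c(Br)c6O[C@H](c6cc(OCc7ccccc7)c(OCc7ccccc7)c(OCc7ccccc7)c6)[C@@H]5OCc5ccccc5)c4O[C@H](c4cc(OCc5ccccc5)c(OCc5ccccc5)c(OCc5ccccc5)c4)[C@@H]3OCc3ccccc3)c2O[C@@H]1c1cc(OCc2ccccc2)c(OCc2ccccc2)c(OCc2ccccc2)c1
F7 | step 15 | capped tetramer with free 3-OH on unit 3 | O[C@@H]1[C@@H](c2c(OCc4ccccc4)cc(OCc4ccccc4)c3c2O[C@H](c2ccc(OCc4ccccc4)c(OCc4ccccc4)c2)[C@H](OCc4ccccc4)C3)c2c(OCc3ccccc3)cc(OCc3ccccc3)c([C@H]3c4c(OCc5ccccc5)cc(OCc5ccccc5)c([C@H]5c6c(OCc7ccccc7)cc(OCc7ccccc7)c(Br)c6O[C@H](c6cc(OCc7ccccc7)c(OCc7ccccc7)c(OCc7ccccc7)c6)[C@@H]5OCc5ccccc5)c4O[C@H](c4cc(OCc5ccccc5)c(OCc5ccccc5)c(OCc5ccccc5)c4)[C@@H]3OCc3ccccc3)c2O[C@@H]1c1cc(OCc2ccccc2)c(OCc2ccccc2)c(OCc2ccccc2)c1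
F8 | step 7 | methyl (2S,3S)-3-[3,4,5-tris(benzyloxy)phenyl]oxirane-2-carboxylate | COC(=O)[C@H]1O[C@H]1c1cc(OCc2ccccc2)c(OCc2ccccc2)c(OCc2ccccc2)c1
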